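The carbocycle is cut at C2–C3 (germacrane numbering). This CH2–CH2 unit lies between C1, next to oxygen-bearing C10, and C4, next to C5, so the ten-membered ring is the [3,3] product of a six-membered C5–C10 ring carrying vinyl and hydroxyl on C10 and isopropenyl on C5. One anionic oxy-Cope step on a divinylcyclohexanol fused to the C6/C7/C11/C12 furan makes C2–C3, breaks C5–C10, sets the E C4=C5 alkene and gives a regiodefined C1=C10 enolate, which is hydroxylated at C1 in the same flask. The furan is later oxidised to the C12 lactone while the C1 hydroxyl closes the C1–O–C4 ether.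

Key step: step 11

Remarks on the chemistry:
- Numbering: C1–C10 ring carbons, C11–C13 lactone/furan carbons, C14 and C15 the methyls on C10 and C4; TBS = tert-butyldimethylsilyl. The target is 1S,4R,8S,10R with a (2S)-2-methyloxirane-2-carboxylate; oxidising (R)-2-methylglycidol changes only the CIP label (R to S), not the geometry.
- Assumption: tributyl(2-methylprop-1-en-1-yl)stannane 12 is taken as a catalogue reagent (otherwise one step from commercial 2-methylprop-1-enylmagnesium bromide and Bu3SnCl).
- Design points: the six-membered ring is closed under Lewis-acid conditions and its ketone is never exposed to base, because enolisation toward C9 expels the C8 silyloxy group and aromatises the ring. Precursor 17 is made as the diastereomer with the C8 silyloxy group cis to the C5 isopropenyl group, because its chair delivers the enolate conformer whose outer face leads to (1S).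

Step 1
Reactants: 1 furan-3,4-diyldimethanol
Product: 3 {4-[(tert-butyldimethylsilyloxy)methyl]furan-3-yl}methanol, via monosodium alkoxide 2 (not isolated)
Conditions: NaH (1.0 equiv), THF, 0 → 23 °C; then TBSCl (1.0 equiv)
Reagents that add atoms: tert-butyldimethylsilyl chloride, CC(C)(C)[Si](C)(C)Cl
Why: Monosilylation of a symmetrical diol through its poorly soluble monosodium alkoxide (McDougal protocol) should stop after one silyl transfer, and no stereocentre is involved.

Step 2
Reactants: 3 {4-[(tert-butyldimethylsilyloxy)methyl]furan-3-yl}methanol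
Product: 5 {2-bromo-4-[(tert-butyldimethylsilyloxy)methyl]furan-3-yl}methanol, via dilithio species 4 (not isolated)
Conditions: n-BuLi (2.2 equiv), DME, −78 → 0 °C; then BrCl2C–CCl2Br, −78 °C; H2O
Reagents that add atoms: 1,2-dibromo-1,1,2,2-tetrachloroethane, ClC(Cl)(Br)C(Cl)(Cl)Br
Why: Alkoxide-directed ortho-lithiation of the 3-furylmethanol places lithium on the furan α-carbon next to the CH2OLi group (the silyl ether on the other side is a much weaker director), and electrophilic bromination of the aryllithium gives the 2-bromofuran.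

Step 3
Reactants: 5 {2-bromo-4-[(tert-butyldimethylsilyloxy)methyl]furan-3-yl}methanol
Product: 6 2-bromo-4-[(tert-butyldimethylsilyloxy)methyl]furan-3-carbaldehyde
Conditions: MnO2 (activated), CH2Cl2, 23 °C
Reagents that add atoms: none
Why: Activated MnO2 oxidises the furylmethanol, a benzylic-type alcohol, to the aldehyde without touching the silyl ether or the C–Br bond.

Step 4
Reactants: 6 2-bromo-4-[(tert-butyldimethylsilyloxy)methyl]furan-3-carbaldehyde; 7 (−)-B-allyldiisopinocampheylborane (from (+)-α-pinene)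
Product: 9 (1S)-1-{2-bromo-4-[(tert-butyldimethylsilyloxy)methyl]furan-3-yl}but-3-en-1-ol, via borinate 8 (not isolated)
Conditions: Et2O, −78 °C (magnesium-salt-free 7); then NaBO3·4H2O, THF/H2O, 23 °C
Reagents that add atoms: none
Why: Brown asymmetric allylboration through a closed chair transition state, in which the isopinocampheyl groups of this reagent direct allyl to the Si face of an aryl aldehyde, should set C8 as S (the sense in which benzaldehyde gives the S alcohol).

Step 5
Reactants: 9 (1S)-1-{2-bromo-4-[(tert-butyldimethylsilyloxy)methyl]furan-3-yl}but-3-en-1-ol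
Product: 10 TBS ether of 9, (1S)-1-(tert-butyldimethylsilyloxy)-1-{2-bromo-4-[(tert-butyldimethylsilyloxy)methyl]furan-3-yl}but-3-ene
Conditions: TBSOTf, 2,6-lutidine, CH2Cl2, −78 → 0 °C
Reagents that add atoms: tert-butyldimethylsilyl triflate, CC(C)(C)[Si](C)(C)OS(=O)(=O)C(F)(F)F
Why: A silyl triflate with a hindered pyridine base silylates the hindered secondary alcohol without acid or strong base, so C8 is not disturbed.

Step 6
Reactants: 10 TBS ether of 9
Product: 11 (3S)-3-{2-bromo-4-[(tert-butyldimethylsilyloxy)methyl]furan-3-yl}-3-(tert-butyldimethylsilyloxy)propanal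
Conditions: OsO4 (2 mol %), NaIO4, 2,6-lutidine, dioxane/H2O, 23 °C
Reagents that add atoms: osmium tetroxide (catalytic, its oxo groups renewed by NaIO4), O=[Os](=O)(=O)=O
Why: Johnson–Lemieux cleavage (dihydroxylation, then periodate glycol cleavage) removes the terminal CH2 of the only alkene present while the aromatic bromofuran is left alone, and C8 is not enolisable.

Step 7
Reactants: 11 (3S)-3-{2-bromo-4-[(tert-butyldimethylsilyloxy)methyl]furan-3-yl}-3-(tert-butyldimethylsilyloxy)propanal; 12 tributyl(2-methylprop-1-en-1-yl)stannane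
Product: 13 (3S)-3-(tert-butyldimethylsilyloxy)-3-{4-[(tert-butyldimethylsilyloxy)methyl]-2-(2-methylprop-1-en-1-yl)furan-3-yl}propanal
Conditions: Pd(PPh3)4 (5 mol %), CuI (10 mol %), DMF, 60 °C
Reagents that add atoms: none
Why: Stille coupling of the 2-bromofuran with the alkenylstannane runs under neutral conditions, which the β-silyloxy aldehyde (prone to base-induced loss of silanol) should tolerate, and no stereocentre is touched.

Step 8
Reactants: 13 (3S)-3-(tert-butyldimethylsilyloxy)-3-{4-[(tert-butyldimethylsilyloxy)methyl]-2-(2-methylprop-1-en-1-yl)furan-3-yl}propanal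
Product: 14 (4S,6S,7R)-4-(tert-butyldimethylsilyloxy)-3-[(tert-butyldimethylsilyloxy)methyl]-7-(prop-1-en-2-yl)-4,5,6,7-tetrahydro-1-benzofuran-6-ol
Conditions: Me2AlCl (1.5 equiv), CH2Cl2, −78 → −40 °C; aq. KNaC4H4O6
Reagents that add atoms: none
Why: Lewis-acid-promoted intramolecular carbonyl-ene cyclisation of the citronellal-to-isopulegol kind joins C5 to C10 through a chair in which the aluminium-bound oxygen and the developing isopropenyl group are both equatorial (hence trans) and the C8 silyloxy group is pseudo-axial to avoid the furan C11 substituent, which should give the 6S,7R isomer, while Me2AlCl also takes up the proton so that furan and silyl ethers see no Brønsted acid.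

Step 9
Reactants: 14 (4S,6S,7R)-tetrahydrobenzofuran-6-ol
Product: 15 (4S,7S)-4-(tert-butyldimethylsilyloxy)-3-[(tert-butyldimethylsilyloxy)methyl]-7-(prop-1-en-2-yl)-4,5-dihydro-1-benzofuran-6(7H)-one
Conditions: Dess–Martin periodinane, NaHCO3, CH2Cl2, 0 → 23 °C
Reagents that add atoms: none
Why: Buffered Dess–Martin oxidation gives the ketone under neutral conditions, so it is not enolised toward C9; the C5 centre is kept, and its cis relation to the C8 silyloxy group is also the more stable one.

Step 10
Reactants: 15 (4S,7S)-dihydrobenzofuranone; 16 vinylmagnesium bromide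
Product: 17 (4S,6S,7R)-6-ethenyl-4-(tert-butyldimethylsilyloxy)-3-[(tert-butyldimethylsilyloxy)methyl]-7-(prop-1-en-2-yl)-4,5,6,7-tetrahydro-1-benzofuran-6-ol (vinyl trans to isopropenyl; hydroxyl, isopropenyl and C8 silyloxy on one face)
Conditions: CeCl3 (anhydrous), THF, −78 °C; aq. NH4Cl
Reagents that add atoms: none
Why: The weakly basic vinylcerium reagent (Imamoto conditions) adds to the enolisable β-silyloxy ketone without deprotonating it, and equatorial attack anti to the pseudo-axial C8 silyloxy group and trans to the C5 isopropenyl group should set C10 as S, giving the trans-dialkenyl carbinol.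

Step 11
Reactants: 17 (4S,6S,7R)-6-ethenyl-7-(prop-1-en-2-yl)tetrahydrobenzofuran-6-ol
Product: 20 (4S,7S,10E)-4-(tert-butyldimethylsilyloxy)-3-[(tert-butyldimethylsilyloxy)methyl]-7-hydroxy-10-methyl-4,5,8,9-tetrahydrocyclodeca[b]furan-6(7H)-one (C1 hydroxy, C10 ketone, E C4=C5), via potassium alkoxide 18 (not isolated), via potassium enolate 19 (not isolated)
Conditions: KN(SiMe3)2 (1.3 equiv), 18-crown-6, THF, −78 → −20 °C; then 2-(phenylsulfonyl)-3-phenyloxaziridine, −78 °C; AcOH, −78 °C
Reagents that add atoms: 2-(phenylsulfonyl)-3-phenyloxaziridine, O=S(=O)(N1OC1c1ccccc1)c1ccccc1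
Why: KN(SiMe3)2 with 18-crown-6 turns the C10 hydroxyl into the dissociated potassium alkoxide 18, whose weakened C5–C10 bond lets the 1,5-diene C2=C1–C10–C5–C4=C3 undergo an anionic oxy-Cope [3,3] shift through a chair with vinyl and isopropenyl both equatorial, so that C2–C3 forms, C5–C10 breaks and enolate 19 results irreversibly. The closest known reaction type is the anionic oxy-Cope ring expansion of trans-1,2-dialkenylcyclohexanols to (E)-cyclodec-5-enones, with oxidation of the enolate by an N-sulfonyloxaziridine in the same flask. The ten-membered ring is not closed end to end: it arises by four-atom expansion of the six-membered ring, so no exo or endo mode applies. The only new stereocentre, C1, should be set as S by attack of the oxaziridine on the outer face of the C1=C10 enolate in the conformer born from the chair (enolate oxygen and C8 silyloxy on the same side of the ring), while C5 and C10 lose their configuration and C8 is untouched. The step needs the [3,3] path over heterolytic C5–C10 cleavage or a [1,3] shift, an E C4=C5 alkene and no participation of the furan C6=C7 bond: the trans-diequatorial alkenyl groups enforce the chair and hence E, the aromatic furan bond is a poor 2π partner, and the enolate is kept cold and quenched with acetic acid at −78 °C so that it cannot equilibrate toward C9 and expel the C8 silyloxy group.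

Step 12
Reactants: 20 C1-hydroxy cyclodecenone; 21 methylmagnesium bromide
Product: 22 (4S,6R,7S,10E)-4-(tert-butyldimethylsilyloxy)-3-[(tert-butyldimethylsilyloxy)methyl]-6,10-dimethyl-4,5,6,7,8,9-hexahydrocyclodeca[b]furan-6,7-diol (1S,10R diol)
Conditions: MeMgBr (4 equiv), CH2Cl2/Et2O, −78 → −40 °C; aq. NH4Cl
Reagents that add atoms: none
Why: Chelation-controlled (Cram chelate) Grignard addition, in which magnesium bridges the C1 oxygen and the C10 carbonyl and methyl enters from the side of C1–H, which is also the outer face of the ring, should set C10 as R, and the fast addition to the chelated ketone at low temperature should outrun enolisation toward C9.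

Step 13
Reactants: 22 1S,10R diol
Product: 25 (1S,4R,8S,10R)-8,13-bis(tert-butyldimethylsilyloxy)-1,4-epoxy-6,10-dihydroxygermacr-7(11)-en-12,6-olide (C6 lactol, mixture of epimers), via furan endoperoxide 23 (not isolated), via hydroxybutenolide 24 (not isolated)
Conditions: O2, visible light, 5,10,15,20-tetraphenylporphyrin (cat.), iPr2NEt, CH2Cl2, −78 °C; then DBU, −78 → 23 °C; aq. citric acid
Reagents that add atoms: dioxygen, O=O
Why: Singlet oxygen adds [4+2] across furan C6/C12, the amine removes the only bridgehead hydrogen (C12–H) of the endoperoxide with O–O cleavage (Kornblum–DeLaMare-type) to give the hydroxybutenolide, and the C4=C5–C6=O enone of its ring-opened keto-carboxylate takes up the C1 hydroxyl in a DBU-mediated 5-exo-trig oxa-Michael addition, in which C4 should become R because the C1–O–C4 bridge can only span one face of the ten-membered ring.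

Step 14
Reactants: 25 ether-bridged C6 lactol
Product: 27 (1S,4R,8S,10R)-8,13-bis(tert-butyldimethylsilyloxy)-1,4-epoxy-10-hydroxygermacra-5,7(11)-dien-12,6-olide (C5=C6 with C4 and C7 cis), via lactol acetate 26 (not isolated)
Conditions: Ac2O (1.5 equiv), Et3N, 4-(dimethylamino)pyridine (cat.), CH2Cl2, 0 → 23 °C
Reagents that add atoms: none
Why: Acetylation of the pseudo-acid hydroxyl of the (Z)-4-oxo-2-enoic acid and loss of acetic acid across C5–C6 is the classical enol-lactonisation to a γ-ylidene butenolide (protoanemonin-type dehydration), in which C5 is the only carbon that can lose a proton, the nine-membered ring allows only the geometry with C4 cis to C7, and the hindered tertiary C10 hydroxyl should not be acetylated at 0 °C.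

Step 15
Reactants: 27 bis-silyl ylidene butenolide
Product: 28 (1S,4R,8S,10R)-1,4-epoxy-8,10,13-trihydroxygermacra-5,7(11)-dien-12,6-olide
Conditions: HF·pyridine, pyridine, THF, 0 → 23 °C
Reagents that add atoms: none
Why: Buffered hydrogen fluoride cleaves the primary and the secondary silyl ether without the basicity that would endanger the enol lactone, and no stereocentre is affected.

Step 16
Reactants: 28 triol
Product: 29 (1S,4R,8S,10R)-13-acetoxy-1,4-epoxy-8,10-dihydroxygermacra-5,7(11)-dien-12,6-olide
Conditions: Ac2O (1.1 equiv), 2,4,6-collidine, CH2Cl2, −20 → 0 °C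
Reagents that add atoms: acetic anhydride, CC(=O)OC(C)=O
Why: Rate-selective acetylation: the primary allylic C13 hydroxyl should react well before the hindered secondary C8 hydroxyl, and the tertiary C10 hydroxyl not at all under a weak base at low temperature.

Step 17
Reactants: 30 (R)-2-methylglycidol
Product: 31 (2S)-2-methyloxirane-2-carboxylic acid (used at once)
Conditions: RuCl3·xH2O (2 mol %), NaIO4, MeCN/EtOAc/H2O, 0 → 23 °C
Reagents that add atoms: water, O
Why: Ruthenium tetroxide generated in the flask (Sharpless conditions) oxidises the primary alcohol of a glycidol to the glycidic acid without opening the epoxide, and the quaternary stereocentre cannot epimerise.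

Step 18
Reactants: 29 13-acetate diol; 31 (2S)-2-methyloxirane-2-carboxylic acid
Product: 33 CNP0142137.1, (1S,4R,8S,10R)-13-acetoxy-1,4-epoxy-10-hydroxy-8-[(2S)-2-methyloxirane-2-carbonyloxy]germacra-5,7(11)-dien-12,6-olide, via mixed anhydride 32 (not isolated)
Conditions: 2,4,6-trichlorobenzoyl chloride, Et3N, THF, 0 °C; then 29, 4-(dimethylamino)pyridine, toluene, 23 °C
Reagents that add atoms: none
Why: Yamaguchi esterification transfers the hindered glycidoyl group to the secondary C8 hydroxyl by retention at both partners, the tertiary C10 hydroxyl is inert, and the epoxide should survive the mild, non-acidic conditions.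

Compound list
1 | furan-3,4-diyldimethanol | OCc1cocc1CO | starting material
2 | sodium [4-(hydroxymethyl)furan-3-yl]methanolate | [Na+].[O-]Cc1cocc1CO | intermediate
3 | {4-[(tert-butyldimethylsilyloxy)methyl]furan-3-yl}methanol | CC(C)(C)[Si](C)(C)OCc1cocc1CO | intermediate
4 | lithium {4-[(tert-butyldimethylsilyloxy)methyl]-2-lithiofuran-3-yl}methanolate | CC(C)(C)[Si](C)(C)OCc1coc([Li])c1CO[Li] | intermediate
5 | {2-bromo-4-[(tert-butyldimethylsilyloxy)methyl]furan-3-yl}methanol | CC(C)(C)[Si](C)(C)OCc1coc(Br)c1CO | intermediate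
6 | 2-bromo-4-[(tert-butyldimethylsilyloxy)methyl]furan-3-carbaldehyde | CC(C)(C)[Si](C)(C)OCc1coc(Br)c1C=O | intermediate
7 | (−)-B-allyldiisopinocampheylborane (from (+)-α-pinene) | C=CCB([C@@H]1C[C@@H]2C[C@@H](C2(C)C)[C@H]1C)[C@@H]1C[C@@H]2C[C@@H](C2(C)C)[C@H]1C | starting material
8 | diisopinocampheylborinate of alcohol 9 | C=CC[C@H](OB([C@@H]1C[C@@H]2C[C@@H](C2(C)C)[C@H]1C)[C@@H]1C[C@@H]2C[C@@H](C2(C)C)[C@H]1C)c1c(Br)occ1CO[Si](C)(C)C(C)(C)C | intermediate
9 | (1S)-1-{2-bromo-4-[(tert-butyldimethylsilyloxy)methyl]furan-3-yl}but-3-en-1-ol | C=CC[C@H](O)c1c(Br)occ1CO[Si](C)(C)C(C)(C)C | intermediate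
10 | (1S)-1-(tert-butyldimethylsilyloxy)-1-{2-bromo-4-[(tert-butyldimethylsilyloxy)methyl]furan-3-yl}but-3-ene | C=CC[C@H](O[Si](C)(C)C(C)(C)C)c1c(Br)occ1CO[Si](C)(C)C(C)(C)C | intermediate
11 | (3S)-3-{2-bromo-4-[(tert-butyldimethylsilyloxy)methyl]furan-3-yl}-3-(tert-butyldimethylsilyloxy)propanal | O=CC[C@H](O[Si](C)(C)C(C)(C)C)c1c(Br)occ1CO[Si](C)(C)C(C)(C)C | intermediate
12 | tributyl(2-methylprop-1-en-1-yl)stannane | CCCC[Sn](CCCC)(CCCC)C=C(C)C | starting material
13 | (3S)-3-(tert-butyldimethylsilyloxy)-3-{4-[(tert-butyldimethylsilyloxy)methyl]-2-(2-methylprop-1-en-1-yl)furan-3-yl}propanal | O=CC[C@H](O[Si](C)(C)C(C)(C)C)c1c(C=C(C)C)occ1CO[Si](C)(C)C(C)(C)C | intermediate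
14 | (4S,6S,7R)-4-(tert-butyldimethylsilyloxy)-3-[(tert-butyldimethylsilyloxy)methyl]-7-(prop-1-en-2-yl)-4,5,6,7-tetrahydro-1-benzofuran-6-ol | CC(C)(C)[Si](C)(C)OCc1coc2[C@H](C(C)=C)[C@@H](O)C[C@H](O[Si](C)(C)C(C)(C)C)c12 | intermediate
15 | (4S,7S)-4-(tert-butyldimethylsilyloxy)-3-[(tert-butyldimethylsilyloxy)methyl]-7-(prop-1-en-2-yl)-4,5-dihydro-1-benzofuran-6(7H)-one | CC(C)(C)[Si](C)(C)OCc1coc2[C@H](C(C)=C)C(=O)C[C@H](O[Si](C)(C)C(C)(C)C)c12 | intermediate
16 | vinylmagnesium bromide | C=C[Mg]Br | starting material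
17 | (4S,6S,7R)-6-ethenyl-4-(tert-butyldimethylsilyloxy)-3-[(tert-butyldimethylsilyloxy)methyl]-7-(prop-1-en-2-yl)-4,5,6,7-tetrahydro-1-benzofuran-6-ol | CC(C)(C)[Si](C)(C)OCc1coc2[C@H](C(C)=C)[C@@](O)(C=C)C[C@H](O[Si](C)(C)C(C)(C)C)c12 | intermediate
18 | potassium alkoxide of 17 | CC(C)(C)[Si](C)(C)OCc1coc2[C@H](C(C)=C)[C@@]([O-])(C=C)C[C@H](O[Si](C)(C)C(C)(C)C)c12.[K+] | intermediate
19 | potassium C1=C10 enolate of (4S,10E)-4-(tert-butyldimethylsilyloxy)-3-[(tert-butyldimethylsilyloxy)methyl]-10-methyl-4,5,8,9-tetrahydrocyclodeca[b]furan-6(7H)-one | CC(C)(C)[Si](C)(C)OCc1coc2/C=C(C)/CC/C=C(\[O-])C[C@H](O[Si](C)(C)C(C)(C)C)c12.[K+] | intermediate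
20 | (4S,7S,10E)-4-(tert-butyldimethylsilyloxy)-3-[(tert-butyldimethylsilyloxy)methyl]-7-hydroxy-10-methyl-4,5,8,9-tetrahydrocyclodeca[b]furan-6(7H)-one | CC(C)(C)[Si](C)(C)OCc1coc2/C=C(C)/CC[C@H](O)C(=O)C[C@H](O[Si](C)(C)C(C)(C)C)c12 | intermediate
21 | methylmagnesium bromide | C[Mg]Br | starting material
22 | (4S,6R,7S,10E)-4-(tert-butyldimethylsilyloxy)-3-[(tert-butyldimethylsilyloxy)methyl]-6,10-dimethyl-4,5,6,7,8,9-hexahydrocyclodeca[b]furan-6,7-diol | CC(C)(C)[Si](C)(C)OCc1coc2/C=C(C)/CC[C@H](O)[C@](C)(O)C[C@H](O[Si](C)(C)C(C)(C)C)c12 | intermediate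
23 | C6,C12-endoperoxide of furan 22 (both faces) | CC(C)(C)[Si](C)(C)OCC1=C2[C@@H](O[Si](C)(C)C(C)(C)C)C[C@@](C)(O)[C@@H](O)CC/C(C)=C/C23OOC1O3 | intermediate
24 | (1S,8S,10R,4E)-8,13-bis(tert-butyldimethylsilyloxy)-1,6,10-trihydroxygermacra-4,7(11)-dien-12,6-olide (C6 lactol) | CC(C)(C)[Si](C)(C)OCC1=C2[C@@H](O[Si](C)(C)C(C)(C)C)C[C@@](C)(O)[C@@H](O)CC/C(C)=C/C2(O)OC1=O | intermediate
25 | (1S,4R,8S,10R)-8,13-bis(tert-butyldimethylsilyloxy)-1,4-epoxy-6,10-dihydroxygermacr-7(11)-en-12,6-olide (C6 lactol) | CC(C)(C)[Si](C)(C)OCC1=C2[C@@H](O[Si](C)(C)C(C)(C)C)C[C@@](C)(O)[C@@H]3CC[C@@](C)(O3)CC2(O)OC1=O | intermediate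
26 | C6 acetate of lactol 25 | CC(C)(C)[Si](C)(C)OCC1=C2[C@@H](O[Si](C)(C)C(C)(C)C)C[C@@](C)(O)[C@@H]3CC[C@@](C)(O3)CC2(OC(C)=O)OC1=O | intermediate
27 | (1S,4R,8S,10R)-8,13-bis(tert-butyldimethylsilyloxy)-1,4-epoxy-10-hydroxygermacra-5,7(11)-dien-12,6-olide | CC(C)(C)[Si](C)(C)OCC1=C2/C(=C\[C@@]3(C)CC[C@H](O3)[C@](C)(O)C[C@@H]2O[Si](C)(C)C(C)(C)C)OC1=O | intermediate
28 | (1S,4R,8S,10R)-1,4-epoxy-8,10,13-trihydroxygermacra-5,7(11)-dien-12,6-olide | OCC1=C2/C(=C\[C@@]3(C)CC[C@H](O3)[C@](C)(O)C[C@@H]2O)OC1=O | intermediate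
29 | (1S,4R,8S,10R)-13-acetoxy-1,4-epoxy-8,10-dihydroxygermacra-5,7(11)-dien-12,6-olide | CC(=O)OCC1=C2/C(=C\[C@@]3(C)CC[C@H](O3)[C@](C)(O)C[C@@H]2O)OC1=O | intermediate
30 | (R)-2-methylglycidol | OC[C@]1(C)CO1 | starting material
31 | (2S)-2-methyloxirane-2-carboxylic acid | OC(=O)[C@]1(C)CO1 | intermediate
32 | (2S)-2-methyloxirane-2-carboxylic 2,4,6-trichlorobenzoic anhydride | O=C(OC(=O)c1c(Cl)cc(Cl)cc1Cl)[C@]1(C)CO1 | intermediate
33 | CNP0142137.1 | CC(=O)OCC1=C2/C(=C\[C@@]3(C)CC[C@H](O3)[C@](C)(O)C[C@@H]2OC(=O)[C@]2(C)CO2)OC1=O | target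

Total step count: 18. Longest linear sequence: 17 (steps 1–16 and 18; step 17 is a one-step branch).

Steps most likely to fail

Step 11. The ten-membered enolate may flip its C1=C10 plane through the ring before oxygen transfer, so that the oxaziridine meets the other face of C1; heterolytic C5–C10 cleavage would add to the loss. The fallback sets out from 17 and changes how C1 is fixed, from facial selection to SN2 inversion. The same one-flask sequence would then deliver the C1 epimer, (4S,7R,10E)-7-hydroxy ketone F1. A Mitsunobu reaction (4-nitrobenzoic acid, PPh3, DIAD, toluene, 0 °C) should convert it with inversion into the (7S)-4-nitrobenzoate F2. Mild methanolysis (K2CO3 cat., MeOH, −10 °C) returns to the route at 20.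

Step 13. Singlet oxygen may undergo an ene reaction at the trisubstituted C4=C5 alkene, or the peroxide may fragment along other lines, before the lactone and the ether are in place. The fallback sets out from 22 and replaces the cycloaddition by electrophilic oxidative furan opening. NBS with NaHCO3 in acetone/H2O at −20 °C should give the (Z)-keto-enal F3 (C6 ketone, C12 aldehyde). DBU (cat., CH2Cl2) should then close the C1–O–C4 ether by oxa-Michael addition to give the ether-bridged keto-enal F4. Pinnick oxidation (NaClO2, NaH2PO4, 2-methylbut-2-ene, t-BuOH/H2O) of the C12 aldehyde returns to the route at 25.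

Step 8. The Lewis acid may ionise the C8 silyl ether next to the furan, or the activated aldehyde may be attacked by the wrong alkene carbon or capture chloride. The fallback sets out from 11 and closes the ring at C5–C6 by palladium catalysis. Addition of 2-methylprop-1-enylmagnesium bromide (THF, −78 °C) should give the allylic alcohol F5. Dess–Martin oxidation gives the enone F6. Intramolecular α-arylation of its dienolate (Pd2(dba)3, Xantphos, K3PO4, toluene, 80 °C), where only closure at C5 gives a six-membered ring, returns to the route at 15.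

Further compounds
F1 | step 11 | (4S,7R,10E)-4-(tert-butyldimethylsilyloxy)-3-[(tert-butyldimethylsilyloxy)methyl]-7-hydroxy-10-methyl-4,5,8,9-tetrahydrocyclodeca[b]furan-6(7H)-one | CC(C)(C)[Si](C)(C)OCc1coc2/C=C(C)/CC[C@@H](O)C(=O)C[C@H](O[Si](C)(C)C(C)(C)C)c12
F2 | step 11 | (7S)-4-nitrobenzoate of 20 | CC(C)(C)[Si](C)(C)OCc1coc2/C=C(C)/CC[C@H](OC(=O)c3ccc(cc3)[N+](=O)[O-])C(=O)C[C@H](O[Si](C)(C)C(C)(C)C)c12
F3 | step 13 | (Z)-keto-enal from oxidative opening of furan 22 | O=C/C(CO[Si](C)(C)C(C)(C)C)=C1\C(=O)/C=C(C)/CC[C@H](O)[C@](C)(O)C[C@@H]1O[Si](C)(C)C(C)(C)C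
F4 | step 13 | 1,4-epoxy-bridged keto-enal | O=C/C(CO[Si](C)(C)C(C)(C)C)=C1\C(=O)C[C@@]2(C)CC[C@H](O2)[C@](C)(O)C[C@@H]1O[Si](C)(C)C(C)(C)C
F5 | step 8 | (1S)-1-{2-bromo-4-[(tert-butyldimethylsilyloxy)methyl]furan-3-yl}-1-(tert-butyldimethylsilyloxy)-5-methylhex-4-en-3-ol (C3 epimers) | CC(C)=CC(O)C[C@H](O[Si](C)(C)C(C)(C)C)c1c(Br)occ1CO[Si](C)(C)C(C)(C)C
F6 | step 8 | (1S)-1-{2-bromo-4-[(tert-butyldimethylsilyloxy)methyl]furan-3-yl}-1-(tert-butyldimethylsilyloxy)-5-methylhex-4-en-3-one | CC(C)=CC(=O)C[C@H](O[Si](C)(C)C(C)(C)C)c1c(Br)occ1CO[Si](C)(C)C(C)(C)C
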